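**Plan**

- Retrosynthesis: the O–CH3 bond of a methyl-protected phenol is cut first. Ring B is then cut at C1'–C2' and C5'–C6', which leaves C1'/C6' as an alkyne and C2'–C5' as a 2-pyrone that has lost CO2. The ethynyl ether is traced back through a vinyl ether and a Baeyer–Villiger C–O bond to 2,3-dibromophenol.
- Enabling feature: ring B carries Br at C2' and C4' and H at C3' and C5', the pattern of C3–C6 of 3,5-dibromo-2-pyrone. C1' (ether oxygen) and C6' (H) can therefore come from an aryl ethynyl ether.
- Forward: ring A is bought with both bromines in place and receives its second oxygen, the methyl ether and the ethynyl ether in six steps. Ring B, the only ring made, arises in step 8 by [4+2] cycloaddition and loss of CO2. Demethylation ends the route.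
- Stereochemistry: the target has no stereocentre and no configured double bond. The sp3 centres and the Z alkene that appear on the way are all erased.

Key step: step 8

Remark: coumalic acid and 2,3-dibromophenol are taken as commercial. The 2-bromovinyl ether of step 6 is drawn as the Z isomer expected to predominate; any E isomer is carried along, since it leads to the same alkyne, only more slowly.

**Route**

Step 1
Reactants: 1 coumalic acid
Product: 2 3,5-dibromo-2H-pyran-2-one
Conditions: NBS (2.5 equiv), LiOAc, MeCN/H2O, rt
Reagents that add atoms: N-bromosuccinimide, O=C1CCC(=O)N1Br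
Why: Electrophilic bromination at C3 together with ipso-bromodecarboxylation of the C5 carboxylate (a Hunsdiecker-type halodecarboxylation) is the established one-step entry from coumalic acid to this dibromopyrone.

Step 2
Reactants: 3 2,3-dibromophenol
Product: 4 3,4-dibromo-2-hydroxybenzaldehyde
Conditions: MgCl2, Et3N, (CH2O)n, THF, reflux; aq HCl work-up
Reagents that add atoms: paraformaldehyde (reacts as formaldehyde), C=O
Why: Magnesium-mediated ortho-formylation (Casnati–Skattebøl reaction) delivers formaldehyde within the magnesium phenoxide chelate to the only free ortho carbon and oxidises the benzylic alkoxide with a second formaldehyde, a protocol known to tolerate ortho-bromophenols.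

Step 3
Reactants: 4 3,4-dibromo-2-hydroxybenzaldehyde
Product: 5 3,4-dibromo-2-methoxybenzaldehyde
Conditions: MeI, K2CO3, DMF, rt
Reagents that add atoms: iodomethane, CI
Why: Williamson ether synthesis on the phenoxide should proceed cleanly once K2CO3 in a dipolar aprotic solvent breaks the hydrogen bond to the aldehyde.

Step 4
Reactants: 5 3,4-dibromo-2-methoxybenzaldehyde
Product: 7 3,4-dibromo-2-methoxyphenol, via aryl formate 6 (not isolated)
Conditions: mCPBA, CH2Cl2, 40 °C; aq Na2SO3/NaHCO3 wash; then K2CO3 (cat.), MeOH, rt
Reagents that add atoms: 3-chloroperoxybenzoic acid (mCPBA), OOC(=O)c1cccc(Cl)c1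
Why: Baeyer–Villiger oxidation of an ortho-alkoxybenzaldehyde (Dakin-type) proceeds by aryl migration in the Criegee adduct because the methoxy group raises the migratory aptitude of the ring over hydride, and the aryl formate is then cleaved by base-catalysed methanolysis.

Step 5
Reactants: 7 3,4-dibromo-2-methoxyphenol
Product: 8 1,2-dibromo-4-(ethenyloxy)-3-methoxybenzene
Conditions: 2,4,6-trivinylcyclotriboroxane·pyridine, Cu(OAc)2 (1 equiv), pyridine, CH2Cl2, rt, air
Reagents that add atoms: 2,4,6-trivinylcyclotriboroxane–pyridine complex, C=CB1OB(C=C)OB(C=C)O1.c1ccncc1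
Why: Copper-mediated oxidative O-vinylation of phenols with the vinylboroxine (Chan–Lam coupling) runs at room temperature and leaves aryl bromides untouched, unlike palladium-based vinylations.

Step 6
Reactants: 8 1,2-dibromo-4-(ethenyloxy)-3-methoxybenzene
Product: 10 (Z)-1,2-dibromo-4-(2-bromoethenyloxy)-3-methoxybenzene, via dibromoethyl ether 9 (not isolated)
Conditions: Br2 (1.0 equiv), CH2Cl2, −78 °C; then DBU, −78 °C → rt
Reagents that add atoms: bromine, BrBr
Why: Bromine adds to the electron-rich enol ether far faster than it substitutes the deactivated ring at −78 °C, and DBU then removes HBr across the labile α-bromo ether (E2, the sequence used to make 2-bromo enol ethers such as 2-bromoglycals), the Z isomer being expected to predominate.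

Step 7
Reactants: 10 (Z)-1,2-dibromo-4-(2-bromoethenyloxy)-3-methoxybenzene
Product: 11 1,2-dibromo-4-(ethynyloxy)-3-methoxybenzene
Conditions: KOtBu (1.5 equiv), THF, −78 → 0 °C; cold pentane/aq NaHCO3 work-up, filtration through basic alumina, used at once
Reagents that add atoms: none
Why: In the Z isomer the hydrogen on the oxygen-bearing carbon is anti-periplanar to bromide, so alkoxide-induced E2 dehydrobromination, the classical route to aryloxyacetylenes, should occur at low temperature where KOtBu leaves the aryl bromides alone.

Step 8
Reactants: 2 3,5-dibromo-2H-pyran-2-one; 11 1,2-dibromo-4-(ethynyloxy)-3-methoxybenzene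
Product: 13 1,2-dibromo-4-(2,4-dibromophenoxy)-3-methoxybenzene, via bridged lactone 12 (not isolated)
Conditions: 2 (2.5 equiv), toluene, 80 °C, slow addition of freshly made 11; then 100 °C until CO2 evolution ends
Reagents that add atoms: none
Why: The electron-poor diene C3=C4–C5=C6 of pyrone 2 and the electron-rich alkyne of 11 should combine in an asynchronous inverse-electron-demand [4+2] cycloaddition that forms C1'–C2' (oxygen-bearing alkyne carbon to pyrone C3) and C5'–C6' (pyrone C6 to the alkyne CH), and the bridged lactone 12 then expels CO2 by retro-[4+2] to leave the benzene ring directly. The closest known reactions are the alkyne Diels–Alder/decarboxylation benzannulation of 2-pyrones and the cycloadditions of 3,5-dibromo-2-pyrone with enol ethers. Ring B, the only ring formed, is closed by intermolecular cycloaddition in which both new σ bonds arise in one step, and it becomes aromatic by cycloreversion, so no oxidation or elimination that could expel the aryloxy group is involved. No stereocentre survives, because the two bridgehead centres of 12 arise as a racemate and vanish with the loss of CO2. The selectivity needed is regiochemical, and the polarisation of both partners should secure it: the nucleophilic terminal carbon of the ynol ether bonds to the electrophilic C6 of the pyrone, as enol ethers do, which places the ether oxygen next to the C3 bromine. Oligomerisation of the labile ynol ether is countered by adding it slowly, freshly made, to an excess of the cheap pyrone.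

Step 9
Reactants: 13 1,2-dibromo-4-(2,4-dibromophenoxy)-3-methoxybenzene
Product: 14 2,3-dibromo-6-(2,4-dibromophenoxy)phenol
Conditions: BBr3, CH2Cl2, −78 °C → rt; then H2O
Reagents that add atoms: none
Why: Lewis acid ether cleavage, in which BBr3 complexes the methoxy oxygen and bromide attacks the methyl group by SN2, while the diaryl ether and the four aryl bromides are inert, as is usual for methoxylated polybrominated diphenyl ethers.

**Compound list**

1 | coumalic acid (2-oxo-2H-pyran-5-carboxylic acid) | O=C(O)C1=COC(=O)C=C1 | starting material
2 | 3,5-dibromo-2H-pyran-2-one | O=C1OC=C(Br)C=C1Br | intermediate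
3 | 2,3-dibromophenol | Oc1cccc(Br)c1Br | starting material
4 | 3,4-dibromo-2-hydroxybenzaldehyde | O=Cc1ccc(Br)c(Br)c1O | intermediate
5 | 3,4-dibromo-2-methoxybenzaldehyde | COc1c(C=O)ccc(Br)c1Br | intermediate
6 | 3,4-dibromo-2-methoxyphenyl formate | COc1c(OC=O)ccc(Br)c1Br | intermediate
7 | 3,4-dibromo-2-methoxyphenol | COc1c(O)ccc(Br)c1Br | intermediate
8 | 1,2-dibromo-4-(ethenyloxy)-3-methoxybenzene | C=COc1ccc(Br)c(Br)c1OC | intermediate
9 | 1,2-dibromo-4-(1,2-dibromoethoxy)-3-methoxybenzene (racemic) | BrCC(Br)Oc1ccc(Br)c(Br)c1OC | intermediate
10 | (Z)-1,2-dibromo-4-(2-bromoethenyloxy)-3-methoxybenzene | Br/C=C\Oc1ccc(Br)c(Br)c1OC | intermediate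
11 | 1,2-dibromo-4-(ethynyloxy)-3-methoxybenzene | C#COc1ccc(Br)c(Br)c1OC | intermediate
12 | 4,7-dibromo-5-(3,4-dibromo-2-methoxyphenoxy)-2-oxabicyclo[2.2.2]octa-5,7-dien-3-one (racemic, one enantiomer drawn) | O=C1O[C@@H]2C=C(Oc3ccc(Br)c(Br)c3OC)[C@@]1(Br)C=C2Br | intermediate
13 | 1,2-dibromo-4-(2,4-dibromophenoxy)-3-methoxybenzene | COc1c(Oc2ccc(Br)cc2Br)ccc(Br)c1Br | intermediate
14 | 2,3-dibromo-6-(2,4-dibromophenoxy)phenol | Oc1c(Oc2ccc(Br)cc2Br)ccc(Br)c1Br | target

**Totals and risks**

Total step count: 9. Longest linear sequence: 8 steps (3 to 14, steps 2 to 9); step 1 supplies the pyrone for the convergent step 8.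

The step most likely to fail is step 8. The ynol ether may oligomerise faster than it is captured by the pyrone, or the two partners may combine in the reverse orientation and give the 3,5-dibromophenyl ether. The fallback gives up the cycloaddition and sets out from phenol 7. Compound 7 would be O-arylated with bis(2,4-dibromophenyl)iodonium chloride F1, itself prepared from 1,3-dibromobenzene with I2 and KIO3 in H2SO4 and precipitated with NaCl. With NaOH in water/dioxane at 80 °C, ligand coupling on trivalent iodine should give the diaryl ether and 2,4-dibromo-1-iodobenzene, and the route is rejoined at 13.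

Second is step 7. The terminal ynol ether may decompose under base or on concentration, the minor E isomer may eliminate only sluggishly, and aryloxide may be lost from the vinyl anion formed at the bromine-bearing carbon. The fallback sets out from 10 and keeps the cycloaddition but never handles the free alkyne. Excess KN(SiMe3)2 in THF at −78 °C would eliminate HBr and deprotonate the alkyne, and Me3SiCl would cap the acetylide as [(3,4-dibromo-2-methoxyphenoxy)ethynyl]trimethylsilane F2, which should survive chromatography and storage. Heating F2 with pyrone 2 in toluene at 110 °C should give, through the silylated bridged lactone F3, [3,5-dibromo-2-(3,4-dibromo-2-methoxyphenoxy)phenyl]trimethylsilane F4, with the silyl group on the carbon that bonds to the unhindered pyrone C6. Protodesilylation with Bu4NF in moist DMF would then rejoin the route at 13.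

Third is step 5. Copper-mediated C–O bond formation may be slow on the hindered, electron-poor ortho-methoxyphenol, so that protodeboronation of the vinylboroxine and oxidative side reactions of the phenol consume the reagents. The fallback sets out from 7 and replaces the oxidative coupling by alkylation and elimination. Excess 1,2-dibromoethane with K2CO3 in MeCN at reflux would give 1,2-dibromo-4-(2-bromoethoxy)-3-methoxybenzene F5, and E2 elimination with KOtBu in THF would rejoin the route at 8.

**Further compounds**

F1 | step 8 | bis(2,4-dibromophenyl)iodonium chloride | [Cl-].Brc1ccc([I+]c2ccc(Br)cc2Br)c(Br)c1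
F2 | step 7 | [(3,4-dibromo-2-methoxyphenoxy)ethynyl]trimethylsilane | COc1c(OC#C[Si](C)(C)C)ccc(Br)c1Br
F3 | step 7 | 4,7-dibromo-5-(3,4-dibromo-2-methoxyphenoxy)-6-(trimethylsilyl)-2-oxabicyclo[2.2.2]octa-5,7-dien-3-one (racemic, one enantiomer drawn) | O=C1O[C@@H]2C([Si](C)(C)C)=C(Oc3ccc(Br)c(Br)c3OC)[C@@]1(Br)C=C2Br
F4 | step 7 | [3,5-dibromo-2-(3,4-dibromo-2-methoxyphenoxy)phenyl]trimethylsilane | COc1c(Oc2c(Br)cc(Br)cc2[Si](C)(C)C)ccc(Br)c1Br
F5 | step 5 | 1,2-dibromo-4-(2-bromoethoxy)-3-methoxybenzene | COc1c(OCCBr)ccc(Br)c1Br
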